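**Locants and remark.** Ring carbons are C1–C10: C3 = ketone, C4 = C(CH3)(OH), C5 = CH–O-isobutyryl, C6 = CH–O (lactone), C7 = lactone ring fusion, C8 = CH–O-isobutyryl, C9 = CH–OH, C10 = CH(CH3), C1/C2 = CH2 (C2 next to C3); C11 = C(=CH2), C12 = lactone C=O, C13 = exocyclic CH2. In these locants the target 25 is (4R,5R,6S,7R,8R,9R,10R). TES = triethylsilyl, TBS = tert-butyldimethylsilyl.
Remark (assumption): the target is made as the open 3-oxo-9-hydroxy form that is drawn; a 3,9-hemiketal, if it forms, is a tautomer in equilibrium with it and needs no step of its own.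

## The problem

The target is a ten-membered carbocycle (C1–C10) without a ring double bond, trans-fused at C6–C7 to an α-methylene-γ-butyrolactone, with seven contiguous stereocenters C4–C10. An end-to-end closure of this ring would have to be done on a saturated chain that already carries five or more stereocenters. C5–O, C6–O, C7–C11 and C8–O are all trans to their neighbours, so on a six-membered ring they would all be equatorial; C4–OH is cis to C5–O, C8–O/C9–O are trans, and C9–OH is cis to the C10 methyl group. Five oxygens must be told apart: tertiary C4–OH and secondary C9–OH stay free, C5–O and C8–O carry isobutyrates, C6–O is in the lactone; the hard pair is C8–OH/C9–OH. The feature that opens the problem is that the C3 ketone and C8 lie 1,6 across the ring (C3–C2–C1–C10–C9–C8) and C8/C9 carry the vicinal oxygens: the ring is a cyclodec-5-enone in disguise, the product of an oxy-Cope ring expansion of a cyclohexane made of C3–C8 with alkenyl groups C2=C1 on C3 and C9=C10 on C8, and the C10 methyl stereocenter sits at the end of the bond that this rearrangement forms. The same C3 carbonyl is 1,5 to C9, so its oxygen can reach C9 through a six-membered ring. Sensitive groups are the α-methylene lactone (nucleophiles, strong base), the C3/C4 α-ketol (acyloin shift), the esters next to a free hydroxyl (acyl migration under base), and any cyclodec-5-enone intermediate (transannular carbonyl–ene closure under acid).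

## Retrosynthesis

**25 ⇒ 24 ⇒ 23 (C8 acyl–O bond; C3–O–C9 bridge).** The target is read as the hydrolysis product of the bridged methyl ketal 24, which comes from 23 by acylation of its only free hydroxyl. The neighbouring cut, mono-acylation or mono-silylation of an 8,9-diol, has only a small steric difference to work with. The ketal ties up exactly the hydroxyl that is 1,5 to the C3 carbonyl and masks the α-ketol at the same time. The forward steps need only an acylation and a mild acid hydrolysis.

**23 ⇒ 22 ⇒ 21 (C9–O bond; epoxide oxygen).** Ketal 23 comes from epoxy ketone 22 by transannular attack of the C3 carbonyl oxygen on C9 and capture of the oxocarbenium ion by methanol; 22 comes from the Z-alkene 21. The neighbour, syn-dihydroxylation of an E-alkene, gives an undifferentiated diol and needs a Cope precursor whose vinyl group was delivered to C3 syn to the axial C4–O bond, against the inherent facial preference. The precursor 21 has two stereocenters and two C–O bonds fewer. The forward reaction must epoxidise the outer face and open at C9 (six-membered ring) with inversion.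

**21 ⇒ 20 ⇒ 18 ⇒ 17 (C5 acyl–O; lactone acyl–O and C12 oxidation level; TES groups).** The lactone is cut to the 2-methylene-1,4-diol unit of 18 (C12–OH, C6–OH), which closes by oxidative lactonisation. C11–C13 is therefore carried as an allylic silyl ether, which survives organometallic reagents and potassium hydride, where a lactone or acrylate would not. The forward steps need TES cleavage beside a tertiary TBS ether and acylation of C5–OH before the epoxide is made.

**17 ⇒ 15 (key: cut C1–C10, re-join C3–C8).** The ten-membered ketone 17 is the anionic oxy-Cope product of the 1-vinyl-2-propenylcyclohexanol 15. Against the ring-closing neighbours (C6–C7, C1–C2, C4–C5) this cut asks for no macrocyclisation, and it places C4–C8 on a chair cyclohexane where the all-trans array is all-equatorial. The precursor is a six-membered ring; the product has the ten-membered ring, the C3 ketone, the C8=C9 alkene and C10. The forward reaction must go through one chair transition state.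

**15 ⇒ 14 ⇒ 13 ⇒ 9 + 11 (C3–vinyl; C8–propenyl; C7–C11 and C8–C9).** The vinyl group is added to ketone 14 along the inherently preferred axial path. The (E)-propenyl group comes from the allyl group of 13. Both C7 and C8 substituents are set in one three-component coupling of enone 9 with the cuprate from 11 and allyl iodide. The forward steps rely on addition anti to the C6 silyloxy group and alkylation anti to the new C7 substituent.

**9 ⇒ 8 ⇒ 7 ⇒ 6 ⇒ 4 ⇒ 3 ⇒ 2 ⇒ 1 (C7=C8; C3–C4; C4–CH3).** The enone is cut at C7=C8 to keto aldehyde 8 (aldol condensation). The C3–C4 bond is cut to methyl ketone 4 and an acetyl-anion equivalent; the C4–CH3 bond is cut to the C2-symmetric bis-Weinreb amide 3 of L-tartaric acid. C5 and C6 come from diethyl L-tartrate 1, and C4 is set by a Felkin–Anh addition next to C5.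

## Roads not taken

**Alternative 1:** (the most obvious) cut C6–C7 and the lactone acyl–O bond; the forward key step is an intramolecular Nozaki–Hiyama–Kishi or Barbier allylation of the seco bromo-aldehyde A1, followed by lactonisation, which would lead to 25. A1 is an open chain with five stereocenters in two groups (C4/C5 and C8–C10) separated by C1–C3, so two asymmetric sequences and a fragment coupling are needed before the key step. The ring must then be closed on a saturated chain without a rigid element, with C6 and C7 set relative to remote centres. The chosen plan pays no macrocyclisation entropy and sets the same centres on a chair.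

**Alternative 2:** cut C1–C2 as an alkene; ring-closing metathesis of diene A2, then saturation of the new C1=C2 bond, would give 25. Ten-membered ring-closing metathesis on an unbiased chain competes with dimerisation, the C1=C2 enone must be reduced beside the more reactive α-methylene lactone, and A2 needs all seven stereocenters and the lactone in place on an open chain.

**Alternative 3:** cut C4–C5; a samarium(II)-mediated pinacol macrocyclisation of the diketo aldehyde A3 would form the cis C4/C5 diol and the ring together. Samarium(II) also reduces the α-methylene lactone and cleaves the C6–O bond α to the aldehyde, the facial course at C4/C5 has no clear control element, and A3 again carries C6–C10 on an open chain.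

Key step: step 11

## Route

Step 1
Reactants: 1 diethyl L-tartrate [diethyl (2R,3R)-2,3-dihydroxybutanedioate]
Product: 2 diethyl (2R,3R)-2,3-bis(triethylsilyloxy)butanedioate
Conditions: TESCl, imidazole, DMF, 0 °C → rt
Reagents that add atoms: chlorotriethylsilane, CC[Si](Cl)(CC)CC
Why: Standard silylation of both secondary hydroxyls; separate TES ethers are chosen over an acetonide so that C5–O/C6–O (the tartrate carbinols) can turn pseudoaxial in step 8 and can later be removed beside a tertiary TBS ether; no stereocenter is touched.

Step 2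
Reactants: 2 diethyl (2R,3R)-2,3-bis(triethylsilyloxy)butanedioate
Product: 3 (2R,3R)-N1,N4-dimethoxy-N1,N4-dimethyl-2,3-bis(triethylsilyloxy)butanediamide
Conditions: MeNH(OMe)·HCl, iPrMgCl, THF, −20 → 0 °C
Reagents that add atoms: N,O-dimethylhydroxylamine hydrochloride, CNOC.Cl
Why: Direct ester-to-Weinreb-amide conversion with the chloromagnesium amide; α-silyloxy esters are not epimerised under these conditions.

Step 3
Reactants: 3 (2R,3R)-N1,N4-dimethoxy-N1,N4-dimethyl-2,3-bis(triethylsilyloxy)butanediamide
Product: 4 (2R,3R)-N-methoxy-N-methyl-4-oxo-2,3-bis(triethylsilyloxy)pentanamide (C4 methyl ketone, C7 amide)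
Conditions: MeMgBr (1.05 equiv), THF, −78 → −20 °C
Reagents that add atoms: methylmagnesium bromide, C[Mg]Br
Why: Weinreb ketone synthesis; the chelated tetrahedral intermediate prevents over-addition, and with one equivalent of Grignard reagent one of the two homotopic amides is converted, so either gives 4.

Step 4
Reactants: 4 (2R,3R)-N-methoxy-N-methyl-4-oxo-2,3-bis(triethylsilyloxy)pentanamide
Product: 6 (2R,3R,4R)-4-(tert-butyldimethylsilyloxy)-5-ethoxy-N-methoxy-N,4-dimethyl-2,3-bis(triethylsilyloxy)hex-5-enamide, via lithium C4-alkoxide 5 (not isolated)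
Conditions: CH2=C(OEt)Li (from ethyl vinyl ether, tBuLi), THF, −78 °C; then TBSOTf, −78 → 0 °C
Reagents that add atoms: ethyl vinyl ether, C=COCC; tert-butyldimethylsilyl trifluoromethanesulfonate, CC(C)(C)[Si](C)(C)OS(=O)(=O)C(F)(F)F
Why: 1,2-Addition of an acetyl-anion equivalent to the α-silyloxy ketone under Felkin–Anh (non-chelation) control, the nucleophile entering anti to the C5–OSi bond past C5–H, sets C4 with C4–O anti to C5–O in the zigzag (the cis C4/C5 pair of the ring); the ketone reacts far faster than the Weinreb amide at −78 °C, and the tertiary alkoxide is silylated in the same flask.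

Step 5
Reactants: 6 (2R,3R,4R)-4-(tert-butyldimethylsilyloxy)-5-ethoxy-N-methoxy-N,4-dimethyl-2,3-bis(triethylsilyloxy)hex-5-enamide
Product: 7 (2R,3R,4R)-4-(tert-butyldimethylsilyloxy)-5-ethoxy-4-methyl-2,3-bis(triethylsilyloxy)hex-5-enal
Conditions: DIBAL-H, THF, −78 °C; Rochelle salt
Reagents that add atoms: none
Why: Weinreb amide reduction stops at the aldehyde through the stable aluminium chelate; enol ether and silyl ethers are inert.

Step 6
Reactants: 7 (2R,3R,4R)-4-(tert-butyldimethylsilyloxy)-5-ethoxy-4-methyl-2,3-bis(triethylsilyloxy)hex-5-enal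
Product: 9 enone (4S,5R,6R)-6-(tert-butyldimethylsilyloxy)-6-methyl-4,5-bis(triethylsilyloxy)cyclohex-2-en-1-one (ring = C3–C8; C3=O, C7=C8, C4(CH3)(OTBS), C5–OTES, C6–OTES), via keto aldehyde 8 (not isolated)
Conditions: 0.05 M HCl, THF–H2O, 0 °C; then Bn2NH·CF3CO2H, benzene, 50 °C
Reagents that add atoms: water, O
Why: Dilute acid unmasks the methyl ketone; dibenzylammonium trifluoroacetate then effects the intramolecular aldol condensation of the methyl ketone carbon (C8) onto the C7 aldehyde (6-enolendo-exo-trig) and dehydration to the conjugated enone; no new stereocenter is formed.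

Step 7
Reactants: 10 2-bromoprop-2-en-1-ol
Product: 11 (2-bromoprop-2-en-1-yloxy)triethylsilane
Conditions: TESCl, imidazole, CH2Cl2, 0 °C
Reagents that add atoms: chlorotriethylsilane, CC[Si](Cl)(CC)CC
Why: Routine silylation of a primary allylic alcohol; it gives the C11–C13 unit with C12 at the alcohol level.

Step 8
Reactants: 9 enone (ring C3–C8); 11 (2-bromoprop-2-en-1-yloxy)triethylsilane
Product: 13 cyclohexanone: 9 saturated at C7/C8, C7 bearing CH2=C(CH2OTES)– trans to C6–OTES, C8 bearing allyl trans to the C7 substituent, via lithium enolate 12 (not isolated)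
Conditions: 11 (2.2 equiv), tBuLi, Et2O, −78 °C; CuI, −40 °C; 9, −78 °C; then HMPA, allyl iodide, −78 → −20 °C
Reagents that add atoms: allyl iodide, C=CCI
Why: Three-component coupling: the alkenyl Gilman cuprate adds to the γ-silyloxy enone anti to the C6–OSi bond (the pseudoaxial γ-alkoxy conformer reacts), which sets C7, and the regiodefined enolate (C4 is quaternary) is allylated anti to the new C7 substituent, which sets C8 trans.

Step 9
Reactants: 13 cyclohexanone with C8 allyl
Product: 14 cyclohexanone: as 13 with (E)-prop-1-enyl at C8
Conditions: [Ir(cod)(PMePh2)2]PF6 (cat., H2-activated), THF, rt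
Reagents that add atoms: none
Why: Iridium-hydride-catalysed 1,3-hydrogen shift moves the terminal double bond by one position to the (E)-propenyl group; the monosubstituted allyl group reacts much faster than the 1,1-disubstituted C11=C13 alkene, and the mild conditions should stop before conjugation with the ketone.

Step 10
Reactants: 14 cyclohexanone with C8 (E)-propenyl
Product: 15 tertiary carbinol: C3(OH)(vinyl), vinyl cis to the C8 propenyl group and trans to C4–OTBS
Conditions: CH2=CHMgBr, CeCl3, THF, −78 °C
Reagents that add atoms: vinylmagnesium bromide, C=C[Mg]Br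
Why: Organocerium 1,2-addition suppresses enolisation of the hindered ketone; in the chair with C5–O, C6–O, C7 and C8 substituents equatorial the C4–OTBS bond is axial, so the vinyl group enters axially anti to it (Felkin–Anh, axial attack), which places it cis to the equatorial propenyl group.

Step 11
Reactants: 15 tertiary carbinol (1-vinyl-2-propenylcyclohexanol)
Product: 17 (Z)-cyclodec-5-enone: ring C1–C10, C3=O, C8=C9 (Z), C4(CH3)(OTBS), C5–OTES, C6–OTES, C7–C(=CH2)CH2OTES, C10–CH3 (10R), via potassium enolate 16 (not isolated)
Conditions: KH, 18-crown-6, THF, 0 → 25 °C; then aq NH4Cl, −78 °C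
Reagents that add atoms: none
Why: Deprotonation gives the potassium alkoxide, which undergoes an anionic oxy-Cope ([3,3]-sigmatropic) rearrangement: the C3–C8 bond breaks as C1–C10 forms, and the C3 ketone appears as its enolate 16. The closest known reaction type is the anionic oxy-Cope ring expansion of 1,2-dialkenylcyclohexanols to cyclodec-5-enones. The ten-membered ring is made by a four-carbon ring expansion through a six-centre chair transition state, not by an end-to-end closure. The cyclohexane is held in the chair with C5–O, C6–O, C7–C11 and the C8 propenyl group equatorial and the C3 vinyl group axial, so the only chair open to it has C7 axial and C4 equatorial on the Cope chair, which gives the (Z)-C8=C9 alkene. C10 is set by chirality transfer from C8: the methyl group of the (E)-propenyl unit sits equatorial on the Cope chair and C1 bonds to the face of C10 that makes it R. The stereocenters C3 and C8 are consumed and C4–C7 are untouched. The step needs chair over boat and [3,3] over [1,3] shift or fragmentation; the rigid all-equatorial substrate, the equatorial methyl group and the irreversible enolate formation secure this. A cold proton quench gives 17, which has no epimerisable centre next to the carbonyl (C4 is quaternary, C2 is CH2).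

Step 12
Reactants: 17 (Z)-cyclodec-5-enone, fully silylated
Product: 18 triol: 17 with free C5–OH, C6–OH and C12–OH, C4–OTBS kept
Conditions: AcOH–THF–H2O (3:1:1), rt
Reagents that add atoms: none
Why: The primary and the two secondary TES ethers are cleaved by dilute acetic acid while the tertiary TBS ether survives (TES/TBS orthogonality); the weak acid is chosen to avoid transannular carbonyl–ene closure of the cyclodec-5-enone.

Step 13
Reactants: 18 triol
Product: 20 α-methylene-γ-lactone (C6–O–C12(=O)–C11(=C13H2)–C7, trans-fused) with free C5–OH, via hydroxy enal 19 (not isolated)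
Conditions: MnO2 (excess), CH2Cl2, rt
Reagents that add atoms: none
Why: Manganese dioxide oxidises only the allylic primary alcohol; the enal is trapped by C6–OH as the five-membered lactol and oxidised on to the lactone (oxidative lactonisation of a 2-methylene-1,4-diol); C5–OH could only give a bridged δ-lactol and should not compete, and the trans fusion follows from the existing C6/C7 configuration.

Step 14
Reactants: 20 lactone with free C5–OH
Product: 21 C5 isobutyrate of 20
Conditions: (iPrCO)2O, DMAP, Et3N, CH2Cl2, rt
Reagents that add atoms: isobutyric anhydride, CC(C)C(=O)OC(=O)C(C)C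
Why: DMAP-catalysed acylation of the only free hydroxyl; it also removes the C5–OH nucleophile, which could open the epoxide at C8 in the next step.

Step 15
Reactants: 21 C5 isobutyrate, Z-C8=C9 alkene
Product: 23 bridged methyl ketal: oxygen bridge C3(OCH3)–O–C9 (9R), free C8–OH (8R), via epoxy ketone 22 (not isolated)
Conditions: DMDO, acetone, 0 °C; then MeOH, CSA (cat.), 0 °C
Reagents that add atoms: dimethyldioxirane, CC1(C)OO1; methanol, CO
Why: The dioxirane epoxidises only the electron-rich Z-alkene, from the outer face of the ring (the inner face is covered by C1–C3), which fixes C8; acid then triggers transannular 6-exo attack of the C3 carbonyl oxygen on C9 with inversion, and methanol traps the oxocarbenium ion, a known mode of epoxide opening by a ketone across a medium ring. The outcome is C9 set, C8–OH free and the α-ketol masked.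

Step 16
Reactants: 23 bridged methyl ketal with free C8–OH
Product: 24 C8 isobutyrate of 23
Conditions: (iPrCO)2O, DMAP, CH2Cl2, rt → 40 °C
Reagents that add atoms: isobutyric anhydride, CC(C)C(=O)OC(=O)C(C)C
Why: Acylation of the single remaining hydroxyl; C9–O is locked in the ketal and C4–O is silylated, so no site selectivity is needed.

Step 17
Reactants: 24 bis-isobutyrate ketal
Product: 25 target, CNP0396108.1
Conditions: 48% aq HF, MeCN, rt
Reagents that add atoms: water, O
Why: Aqueous HF cleaves the tertiary TBS ether and hydrolyses the bicyclic mixed ketal to the C3 ketone and C9–OH; acidic conditions avoid acyl migration, acyloin shift and conjugate addition to the methylene lactone.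

## Compound list

1 | diethyl L-tartrate | CCOC(=O)[C@H](O)[C@@H](O)C(=O)OCC | starting material
2 | diethyl (2R,3R)-2,3-bis(triethylsilyloxy)butanedioate | CCOC(=O)[C@H](O[Si](CC)(CC)CC)[C@@H](O[Si](CC)(CC)CC)C(=O)OCC | intermediate
3 | bis-Weinreb amide | CON(C)C(=O)[C@H](O[Si](CC)(CC)CC)[C@@H](O[Si](CC)(CC)CC)C(=O)N(C)OC | intermediate
4 | C4 methyl ketone / C7 Weinreb amide | CC(=O)[C@H](O[Si](CC)(CC)CC)[C@@H](O[Si](CC)(CC)CC)C(=O)N(C)OC | intermediate
5 | lithium C4-alkoxide (1-ethoxyvinyl adduct) | [Li+].C=C(OCC)[C@](C)([O-])[C@H](O[Si](CC)(CC)CC)[C@@H](O[Si](CC)(CC)CC)C(=O)N(C)OC | intermediate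
6 | C4–OTBS 1-ethoxyvinyl Weinreb amide | C=C(OCC)[C@](C)(O[Si](C)(C)C(C)(C)C)[C@H](O[Si](CC)(CC)CC)[C@@H](O[Si](CC)(CC)CC)C(=O)N(C)OC | intermediate
7 | aldehyde | C=C(OCC)[C@](C)(O[Si](C)(C)C(C)(C)C)[C@H](O[Si](CC)(CC)CC)[C@@H](O[Si](CC)(CC)CC)C=O | intermediate
8 | keto aldehyde | CC(=O)[C@](C)(O[Si](C)(C)C(C)(C)C)[C@H](O[Si](CC)(CC)CC)[C@@H](O[Si](CC)(CC)CC)C=O | intermediate
9 | enone (ring C3–C8) | O=C1[C@](C)(O[Si](C)(C)C(C)(C)C)[C@H](O[Si](CC)(CC)CC)[C@@H](O[Si](CC)(CC)CC)C=C1 | intermediate
10 | 2-bromoprop-2-en-1-ol | OCC(Br)=C | starting material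
11 | (2-bromoprop-2-en-1-yloxy)triethylsilane | C=C(Br)CO[Si](CC)(CC)CC | intermediate
12 | lithium enolate of the conjugate adduct | [Li+].[O-]C1=C[C@@H](C(=C)CO[Si](CC)(CC)CC)[C@H](O[Si](CC)(CC)CC)[C@@H](O[Si](CC)(CC)CC)[C@@]1(C)O[Si](C)(C)C(C)(C)C | intermediate
13 | C7-alkenyl, C8-allyl cyclohexanone | O=C1[C@](C)(O[Si](C)(C)C(C)(C)C)[C@H](O[Si](CC)(CC)CC)[C@@H](O[Si](CC)(CC)CC)[C@H](C(=C)CO[Si](CC)(CC)CC)[C@H]1CC=C | intermediate
14 | C8-(E)-propenyl cyclohexanone | O=C1[C@](C)(O[Si](C)(C)C(C)(C)C)[C@H](O[Si](CC)(CC)CC)[C@@H](O[Si](CC)(CC)CC)[C@H](C(=C)CO[Si](CC)(CC)CC)[C@H]1/C=C/C | intermediate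
15 | 1-vinyl-2-propenylcyclohexanol | O[C@]1(C=C)[C@](C)(O[Si](C)(C)C(C)(C)C)[C@H](O[Si](CC)(CC)CC)[C@@H](O[Si](CC)(CC)CC)[C@H](C(=C)CO[Si](CC)(CC)CC)[C@H]1/C=C/C | intermediate
16 | potassium enolate of 17 | [K+].[O-]/C1=C\C[C@@H](C)/C=C\[C@@H](C(=C)CO[Si](CC)(CC)CC)[C@H](O[Si](CC)(CC)CC)[C@@H](O[Si](CC)(CC)CC)[C@@]1(C)O[Si](C)(C)C(C)(C)C | intermediate
17 | (Z)-cyclodec-5-enone | O=C1CC[C@@H](C)/C=C\[C@@H](C(=C)CO[Si](CC)(CC)CC)[C@H](O[Si](CC)(CC)CC)[C@@H](O[Si](CC)(CC)CC)[C@@]1(C)O[Si](C)(C)C(C)(C)C | intermediate
18 | triol (C5–OH, C6–OH, C12–OH) | O=C1CC[C@@H](C)/C=C\[C@@H](C(=C)CO)[C@H](O)[C@@H](O)[C@@]1(C)O[Si](C)(C)C(C)(C)C | intermediate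
19 | hydroxy enal | O=C1CC[C@@H](C)/C=C\[C@@H](C(=C)C=O)[C@H](O)[C@@H](O)[C@@]1(C)O[Si](C)(C)C(C)(C)C | intermediate
20 | α-methylene lactone, free C5–OH | O=C1CC[C@@H](C)/C=C\[C@@H]2[C@H](OC(=O)C2=C)[C@@H](O)[C@@]1(C)O[Si](C)(C)C(C)(C)C | intermediate
21 | C5 isobutyrate | O=C1CC[C@@H](C)/C=C\[C@@H]2[C@H](OC(=O)C2=C)[C@@H](OC(=O)C(C)C)[C@@]1(C)O[Si](C)(C)C(C)(C)C | intermediate
22 | 8,9-epoxy ketone | O=C1CC[C@@H](C)[C@@H]3O[C@@H]3[C@@H]2[C@H](OC(=O)C2=C)[C@@H](OC(=O)C(C)C)[C@@]1(C)O[Si](C)(C)C(C)(C)C | intermediate
23 | bridged methyl ketal, free C8–OH | CO[C@]13CC[C@@H](C)[C@@H](O3)[C@H](O)[C@@H]2[C@H](OC(=O)C2=C)[C@@H](OC(=O)C(C)C)[C@@]1(C)O[Si](C)(C)C(C)(C)C | intermediate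
24 | bis-isobutyrate ketal | CO[C@]13CC[C@@H](C)[C@@H](O3)[C@H](OC(=O)C(C)C)[C@@H]2[C@H](OC(=O)C2=C)[C@@H](OC(=O)C(C)C)[C@@]1(C)O[Si](C)(C)C(C)(C)C | intermediate
25 | CNP0396108.1 | C=C1C(=O)O[C@H]2[C@H]1[C@@H](OC(=O)C(C)C)[C@H](O)[C@H](C)CCC(=O)[C@](C)(O)[C@@H]2OC(=O)C(C)C | target

## Step count and risks

Total step count: 17. Longest linear sequence: 16 steps (steps 1–6 and 8–17, from diethyl L-tartrate); step 7 is a one-step side branch.

**Step 11 (key step).** The rearrangement may leave the chair path and go through a boat, which would give the E-alkene and the C10 epimer. A silyl group may also migrate from C4–O or C5–O to the C3 oxyanion and remove the charge that drives the reaction, or the congested alkoxide may fragment. The fallback drops the oxyanion and uses the neutral siloxy-Cope manifold. From 15, N-(trimethylsilyl)imidazole gives the C3 trimethylsilyl ether F1. Thermolysis of F1 (decalin, about 200 °C, base-washed glass) should give the trimethylsilyl enol ether F2 through the same chair; the C3 oxygen substituent should favour this [3,3] shift over the all-carbon 1,5-diene C13=C11–C7–C8–C9=C10. Mild hydrolysis of F2 (KF, MeOH) returns to the route at 17.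

**Step 8.** Facial selectivity at C7 may be poor, because the conformer with a pseudoaxial C6–OTES group also has the C4 methyl group pseudoaxial on the same face; the enolate may also be trapped incompletely. The fallback replaces substrate control by catalyst control. From 11, bromine–lithium exchange and quenching with 2-isopropoxy-4,4,5,5-tetramethyl-1,3,2-dioxaborolane give the pinacol alkenylboronate F3. A rhodium(I)/chiral-ligand Hayashi–Miyaura 1,4-addition of F3 to 9 gives the C7-alkenyl ketone F4 with the face chosen by the ligand. Allylation of F4 at C8 (LiHMDS, allyl iodide; only C8 can be enolised) returns to the route at 13.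

**Step 6.** The C5 silyloxy group may be lost by β-elimination, or C6 may epimerise, through the enol or enamine of the aldehyde before the ring closes. The fallback avoids enolisable aldehyde chemistry. From 7, N-bromosuccinimide in wet THF converts the 1-ethoxyvinyl group into the bromomethyl ketone F5. Samarium(II) iodide at −78 °C forms the C8 enolate regiospecifically and adds it to the C7 aldehyde (Reformatsky-type closure) to give the β-hydroxy ketone F6. Mesylation and elimination (MsCl, Et3N) of F6 return to the route at 9.

**Step 15.** Epoxidation may occur on the other face of the Z-alkene, since a Z-cyclodecene is more mobile than an E-isomer; this would end in the 8,9-bis-epimer. A transannular hydride shift or attack by methanol instead of the carbonyl oxygen may also compete. The fallback is a reagent-controlled Shi epoxidation (fructose-derived ketone, Oxone, buffered) of 21, with the face set by the catalyst enantiomer. It delivers 22, where the route is rejoined, and makes no new compound (F0).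

**Step 9.** The double bond may migrate past the propenyl stage into conjugation with the C3 ketone, an E/Z mixture may form, or the C11=C13 allylic silyl ether may isomerise. The fallback is a direct α-alkenylation. From 9, the cuprate addition of step 8 is quenched with chlorotrimethylsilane to give the trimethylsilyl enol ether F7. Palladium-catalysed coupling of F7 with (E)-1-bromopropene in the presence of tributyltin fluoride (tin-enolate α-alkenylation, alkene geometry retained) gives 14 directly, where the route is rejoined.

**Step 10.** The hindered ketone may be enolised instead of attacked, with loss of the C8 configuration or conjugation of the propenyl group. The fallback uses a smaller, less basic nucleophile. From 14, lithium (trimethylsilyl)acetylide with CeCl3 adds axially to give the alkynyl carbinol F8. Potassium carbonate in methanol gives the terminal alkyne F9, and Lindlar semi-hydrogenation of F9 returns to the route at 15.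

## Further compounds

F1 | step 11 | C3 trimethylsilyl ether of 15 | C[Si](C)(C)O[C@]1(C=C)[C@](C)(O[Si](C)(C)C(C)(C)C)[C@H](O[Si](CC)(CC)CC)[C@@H](O[Si](CC)(CC)CC)[C@H](C(=C)CO[Si](CC)(CC)CC)[C@H]1/C=C/C
F2 | step 11 | trimethylsilyl enol ether of 17 | C[Si](C)(C)O/C1=C\C[C@@H](C)/C=C\[C@@H](C(=C)CO[Si](CC)(CC)CC)[C@H](O[Si](CC)(CC)CC)[C@@H](O[Si](CC)(CC)CC)[C@@]1(C)O[Si](C)(C)C(C)(C)C
F3 | step 8 | pinacol [3-(triethylsilyloxy)prop-1-en-2-yl]boronate | CC1(C)OB(OC1(C)C)C(=C)CO[Si](CC)(CC)CC
F4 | step 8 | C7-alkenyl cyclohexanone (13 without the C8 allyl group) | O=C1[C@](C)(O[Si](C)(C)C(C)(C)C)[C@H](O[Si](CC)(CC)CC)[C@@H](O[Si](CC)(CC)CC)[C@H](C(=C)CO[Si](CC)(CC)CC)C1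
F5 | step 6 | bromomethyl ketone aldehyde | BrCC(=O)[C@](C)(O[Si](C)(C)C(C)(C)C)[C@H](O[Si](CC)(CC)CC)[C@@H](O[Si](CC)(CC)CC)C=O
F6 | step 6 | β-hydroxy ketone (C7 carbinol, either epimer) | O=C1[C@](C)(O[Si](C)(C)C(C)(C)C)[C@H](O[Si](CC)(CC)CC)[C@@H](O[Si](CC)(CC)CC)C(O)C1
F0 | step 15 | none | none
F7 | step 9 | trimethylsilyl enol ether of the conjugate adduct | C[Si](C)(C)OC1=C[C@@H](C(=C)CO[Si](CC)(CC)CC)[C@H](O[Si](CC)(CC)CC)[C@@H](O[Si](CC)(CC)CC)[C@@]1(C)O[Si](C)(C)C(C)(C)C
F8 | step 10 | C3 (trimethylsilyl)ethynyl carbinol | O[C@]1(C#C[Si](C)(C)C)[C@](C)(O[Si](C)(C)C(C)(C)C)[C@H](O[Si](CC)(CC)CC)[C@@H](O[Si](CC)(CC)CC)[C@H](C(=C)CO[Si](CC)(CC)CC)[C@H]1/C=C/C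
F9 | step 10 | C3 ethynyl carbinol | O[C@]1(C#C)[C@](C)(O[Si](C)(C)C(C)(C)C)[C@H](O[Si](CC)(CC)CC)[C@@H](O[Si](CC)(CC)CC)[C@H](C(=C)CO[Si](CC)(CC)CC)[C@H]1/C=C/C
A1 | alternative 1 | seco bromo-aldehyde (C6 aldehyde, C7=C11 bromomethyl acrylate) | O=C[C@@H](OC(=O)C(C)C)[C@@](C)(O[Si](C)(C)C(C)(C)C)C(=O)CC[C@@H](C)[C@@H](O[Si](CC)(CC)CC)[C@H](OC(=O)C(C)C)/C=C(\CBr)C(=O)OC
A2 | alternative 2 | diene for ring-closing metathesis at C1=C2 | C=CC(=O)[C@](C)(O)[C@H](OC(=O)C(C)C)[C@H]1OC(=O)C(=C)[C@@H]1[C@@H](OC(=O)C(C)C)[C@H](O)[C@H](C)C=C
A3 | alternative 3 | diketo aldehyde for pinacol closure at C4–C5 | CC(=O)C(=O)CC[C@@H](C)[C@@H](O[Si](CC)(CC)CC)[C@H](OC(=O)C(C)C)[C@H]1C(=C)C(=O)O[C@@H]1C=O
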